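**Plan**
Numbering used: oxolane O1, C2 (aryl), C3 (arm carbon C9), C4 (side chain, carbinol carbon C7'), C5.
Retrosynthesis: cut aryl–C2 together with C3–C9 in one three-component event on the enol ether O1–C2=C3 of a 3-substituted 2,3-dihydrofuran; return C2=C3 to a lactone carbonyl at C2; then cut O1–C2 (lactone) and C4–C7' (aldol).
Forward: an anti-aldol joins the C7' aldehyde to a succinate imide (C4–C7'); reductive auxiliary removal closes the oxolane as a γ-lactone (O1–C2); lactone → lactol → dihydrofuran; key carbo-arylation; deprotection.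
Stereochemistry: C4 and C7' come from one auxiliary-controlled anti-aldol; C3 and C2 are both relayed from C4 in the key event (C3 anti to the C4 side chain, C2 anti to the C3 arm through a temporary ring).
Enabling feature: O1 flanks C2, so O1–C2=C3 is nucleophilic at C3 and becomes electrophilic at C2. The C9 oxygen is 1,3 to C2, so its pivaloyl group can bridge C2 as a six-membered 1,3-dioxan-2-ylium ring that forces 2,3-trans aryl delivery; the all-trans ring is also the thermodynamic isomer.

Key step: step 9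

Abbreviations: TBS = tert-butyldimethylsilyl; Ar(TBS) = 4-[(tert-butyldimethylsilyl)oxy]-3-methoxyphenyl; Piv = 2,2-dimethylpropanoyl.
Assumption (chemistry): the chelated magnesium enolate of 3 is taken to react with the π-facial sense of chelate-controlled imide alkylation, so the (R)-auxiliary leads to the (3S) anti adduct; were the sense opposite, the (S)-auxiliary would serve with no other change.

**Step 1**
Reactants: 1 (R)-4-benzyl-1,3-oxazolidin-2-one; 2 methyl 4-chloro-4-oxobutanoate
Product: 3 methyl 4-[(4R)-4-benzyl-2-oxo-1,3-oxazolidin-3-yl]-4-oxobutanoate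
Conditions: n-BuLi, THF, −78 °C; then 2, −78 → 0 °C
Reagents that add atoms: none
Why: N-acylation of the lithiated oxazolidinone by the acid chloride (standard imide formation); no stereocenter is formed.

**Step 2**
Reactants: 3; 4 4-[(tert-butyldimethylsilyl)oxy]-3-methoxybenzaldehyde
Product: 6 methyl (3S)-4-[(4R)-4-benzyl-2-oxo-1,3-oxazolidin-3-yl]-3-[(R)-Ar(TBS)(hydroxy)methyl]-4-oxobutanoate, via trimethylsilyl ether 5 (not isolated)
Conditions: MgCl2 (0.1 equiv), Et3N, Me3SiCl, EtOAc, 23 °C; then CF3CO2H (cat.), MeOH, 0 °C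
Reagents that add atoms: none
Why: Magnesium-halide-catalysed direct anti-aldol reaction of an N-acyloxazolidinone: Et3N/MgCl2 should enolize only the chelating imide CH2 (not the ester CH2), the chelated (Z)-enolate should add to the non-enolizable aryl aldehyde on the face away from the benzyl group to set C4 and C7' together (anti), silylation of the aldolate turns the magnesium over, and brief methanolysis frees the alcohol.

**Step 3**
Reactants: 6
Product: 7 methyl (3S)-4-[(4R)-4-benzyl-2-oxo-1,3-oxazolidin-3-yl]-3-[(R)-Ar(TBS)(TBS-oxy)methyl]-4-oxobutanoate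
Conditions: t-BuMe2SiOSO2CF3, 2,6-lutidine, CH2Cl2, −78 → 0 °C
Reagents that add atoms: tert-butyldimethylsilyl trifluoromethanesulfonate, CC(C)(C)[Si](C)(C)OS(=O)(=O)C(F)(F)F
Why: Silylation of the secondary benzylic alcohol with a silyl triflate; it blocks retro-aldol and lactonization through the C7' oxygen and keeps this oxygen from bridging to C2 later.

**Step 4**
Reactants: 7
Product: 9 (4R)-4-[(R)-Ar(TBS)(TBS-oxy)methyl]oxolan-2-one, via hydroxy ester 8 (not isolated)
Conditions: NaBH4, THF/H2O (4:1), 0 → 23 °C; then pyridinium p-toluenesulfonate (cat.), toluene, 50 °C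
Reagents that add atoms: none
Why: Borohydride cleaves the N-acyloxazolidinone reductively to the C5 primary alcohol while the methyl ester should survive, and the new hydroxyl closes the oxolane as a γ-lactone on the C2 ester (5-exo-trig, O1–C2 bond); C4 is not touched.

**Step 5**
Reactants: 9
Product: 10 (4R)-4-[(R)-Ar(TBS)(TBS-oxy)methyl]oxolan-2-ol (anomer mixture)
Conditions: i-Bu2AlH (1.1 equiv), CH2Cl2, −78 °C; aqueous potassium sodium tartrate
Reagents that add atoms: none
Why: Partial reduction of a γ-lactone to the lactol; the tetrahedral aluminium hemiacetal is stable at −78 °C until work-up.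

**Step 6**
Reactants: 10
Product: 12 (3R)-3-[(R)-Ar(TBS)(TBS-oxy)methyl]-2,3-dihydrofuran, via anomeric mesylate 11 (not isolated)
Conditions: MeSO2Cl, Et3N (excess), CH2Cl2, −40 → 40 °C; chromatography on Et3N-deactivated silica
Reagents that add atoms: none
Why: Sulfonylation of the anomeric hydroxyl and amine-induced elimination across C2–C3 (the only β-elimination open) gives the cyclic enol ether, as in furanoid glycal formation from 2-deoxy lactols.

**Step 7**
Reactants: 13 4-bromo-2-methoxyphenol
Product: 14 (4-bromo-2-methoxyphenoxy)(tert-butyl)dimethylsilane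
Conditions: t-BuMe2SiCl, imidazole, DMF, 23 °C
Reagents that add atoms: tert-butyldimethylsilyl chloride, CC(C)(C)[Si](C)(C)Cl
Why: Standard silylation of a phenol, so that the aryl donor tolerates lithiation and the final fluoride step frees all three silyl ethers together.

**Step 8**
Reactants: 14
Product: 16 bromo{4-[(tert-butyldimethylsilyl)oxy]-3-methoxyphenyl}zinc, via aryllithium 15 (not isolated)
Conditions: n-BuLi (1.0 equiv), Et2O/toluene, −78 °C; then ZnBr2 (1.0 equiv, Et2O), −78 → 0 °C; used as the solution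
Reagents that add atoms: zinc dibromide, Br[Zn]Br
Why: Bromine–lithium exchange followed by transmetalation with one equivalent of ZnBr2 gives the arylzinc bromide (one aryl group per zinc, present in solution as its lithium bromide adduct), whose C–Zn carbon is para to the silyloxy group, so the regiochemistry on the arene is fixed before the coupling.

**Step 9**
Reactants: 12; 16
Product: 18 [(2R,3S,4R)-2-Ar(TBS)-4-[(R)-Ar(TBS)(TBS-oxy)methyl]oxolan-3-yl]methyl 2,2-dimethylpropanoate, via dioxanylium triflate 17 (not isolated)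
Conditions: ICH2OPiv (1.1 equiv), AgOSO2CF3 (1.1 equiv, toluene), 2,6-di-tert-butyl-4-methylpyridine (0.2 equiv), 4 Å sieves, CH2Cl2, −78 °C; then 16 (1.5 equiv), −78 → −20 °C
Reagents that add atoms: iodomethyl 2,2-dimethylpropanoate (iodomethyl pivalate), CC(C)(C)C(=O)OCI
Why: Proposed new method: the enol ether of 12 (O1–C2=C3) should attack the silver-activated pivaloyloxymethyl electrophile through C3 on the face anti to the C4 side chain; the C2 oxocarbenium ion is then captured by the pivalate carbonyl oxygen (6-exo-trig onto C2=O1+) to give the cis-fused 1,3-dioxan-2-ylium ion 17, which the arylzinc bromide 16 opens at C2 with inversion, forming the aryl–C2 bond trans to the C3 arm. The closest known reaction types are the Prins acyloxymethylation of alkenes with formaldehyde in carboxylic anhydrides (which runs through the same 1,3-dioxan-2-ylium ions), the Lewis-acid three-component coupling of cyclic enol ethers with aldehydes and a third nucleophile, and the 1,2-trans C-arylation of acyl-participating glycosyl bromides with arylzinc reagents. C3 is set by the C4 substituent (steric approach control on the nearly flat dihydrofuran) and C2 by the temporary dioxanylium ring, so both new centers are relayed from C4; without the bridge, inside attack on the open oxocarbenium ion could favour the 2,3-cis isomer. The step needs C3-regioselective attack (secured by polarization of the enol ether by O1), aryl transfer to C2 and not to the acyl carbon (secured by the tert-butyl group and the acetal character of C2), and survival of the benzylic silyl ether (low temperature, no protic acid, hindered pyridine buffer). The arylzinc bromide, in a weakly coordinating solvent, should be nucleophilic enough for the cationic C2 yet too mild to add to the pivalate ester. The all-trans product is also the thermodynamically preferred ring isomer.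

**Step 10**
Reactants: 18
Product: 20 (2R,3S,4R)-2-(4-hydroxy-3-methoxyphenyl)-3-(hydroxymethyl)-4-[(R)-hydroxy(4-hydroxy-3-methoxyphenyl)methyl]oxolane, via triol pivalate 19 (not isolated)
Conditions: Bu4NF (3.3 equiv), THF, 0 → 23 °C; then NaOMe, MeOH, 40 °C; aqueous NH4Cl
Reagents that add atoms: none
Why: Fluoride cleaves the three silyl ethers and methoxide-catalysed transesterification removes the pivalate helper; no acid is present and the temperature is kept low, so the benzylic centers C2 and C7' should not ionize.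

**Compound list**
1 | (R)-4-benzyl-1,3-oxazolidin-2-one | O=C1N[C@H](Cc2ccccc2)CO1 | starting material
2 | methyl 4-chloro-4-oxobutanoate | COC(=O)CCC(Cl)=O | starting material
3 | methyl 4-[(4R)-4-benzyl-2-oxo-1,3-oxazolidin-3-yl]-4-oxobutanoate | COC(=O)CCC(=O)N1[C@H](Cc2ccccc2)COC1=O | intermediate
4 | 4-[(tert-butyldimethylsilyl)oxy]-3-methoxybenzaldehyde | COc1cc(C=O)ccc1O[Si](C)(C)C(C)(C)C | starting material
5 | methyl (3S)-4-[(4R)-4-benzyl-2-oxo-1,3-oxazolidin-3-yl]-3-[(R)-Ar(TBS)(trimethylsilyloxy)methyl]-4-oxobutanoate | COc1cc([C@H](O[Si](C)(C)C)[C@H](CC(=O)OC)C(=O)N2[C@H](Cc3ccccc3)COC2=O)ccc1O[Si](C)(C)C(C)(C)C | intermediate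
6 | methyl (3S)-4-[(4R)-4-benzyl-2-oxo-1,3-oxazolidin-3-yl]-3-[(R)-Ar(TBS)(hydroxy)methyl]-4-oxobutanoate | COc1cc([C@H](O)[C@H](CC(=O)OC)C(=O)N2[C@H](Cc3ccccc3)COC2=O)ccc1O[Si](C)(C)C(C)(C)C | intermediate
7 | methyl (3S)-4-[(4R)-4-benzyl-2-oxo-1,3-oxazolidin-3-yl]-3-[(R)-Ar(TBS)(TBS-oxy)methyl]-4-oxobutanoate | COc1cc([C@H](O[Si](C)(C)C(C)(C)C)[C@H](CC(=O)OC)C(=O)N2[C@H](Cc3ccccc3)COC2=O)ccc1O[Si](C)(C)C(C)(C)C | intermediate
8 | methyl (3R,4R)-4-Ar(TBS)-4-(TBS-oxy)-3-(hydroxymethyl)butanoate | COc1cc([C@H](O[Si](C)(C)C(C)(C)C)[C@H](CC(=O)OC)CO)ccc1O[Si](C)(C)C(C)(C)C | intermediate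
9 | (4R)-4-[(R)-Ar(TBS)(TBS-oxy)methyl]oxolan-2-one | COc1cc([C@H](O[Si](C)(C)C(C)(C)C)[C@H]2COC(=O)C2)ccc1O[Si](C)(C)C(C)(C)C | intermediate
10 | (4R)-4-[(R)-Ar(TBS)(TBS-oxy)methyl]oxolan-2-ol (anomer mixture) | COc1cc([C@H](O[Si](C)(C)C(C)(C)C)[C@H]2COC(O)C2)ccc1O[Si](C)(C)C(C)(C)C | intermediate
11 | (4R)-4-[(R)-Ar(TBS)(TBS-oxy)methyl]oxolan-2-yl methanesulfonate | COc1cc([C@H](O[Si](C)(C)C(C)(C)C)[C@H]2COC(OS(C)(=O)=O)C2)ccc1O[Si](C)(C)C(C)(C)C | intermediate
12 | (3R)-3-[(R)-Ar(TBS)(TBS-oxy)methyl]-2,3-dihydrofuran | COc1cc([C@H](O[Si](C)(C)C(C)(C)C)[C@H]2COC=C2)ccc1O[Si](C)(C)C(C)(C)C | intermediate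
13 | 4-bromo-2-methoxyphenol | COc1cc(Br)ccc1O | starting material
14 | (4-bromo-2-methoxyphenoxy)(tert-butyl)dimethylsilane | COc1cc(Br)ccc1O[Si](C)(C)C(C)(C)C | intermediate
15 | {4-[(tert-butyldimethylsilyl)oxy]-3-methoxyphenyl}lithium | COc1cc([Li])ccc1O[Si](C)(C)C(C)(C)C | intermediate
16 | bromo{4-[(tert-butyldimethylsilyl)oxy]-3-methoxyphenyl}zinc | COc1cc([Zn]Br)ccc1O[Si](C)(C)C(C)(C)C | intermediate
17 | cis-fused 2-tert-butyl-furo[2,3-d][1,3]dioxin-1-ium trifluoromethanesulfonate bearing the C4 side chain (pivaloxonium bridge from C9–O to C2, anti to the side chain) | COc1cc([C@H](O[Si](C)(C)C(C)(C)C)[C@H]2CO[C@@H]3[O+]=C(C(C)(C)C)OC[C@H]23)ccc1O[Si](C)(C)C(C)(C)C.[O-]S(=O)(=O)C(F)(F)F | intermediate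
18 | [(2R,3S,4R)-2-Ar(TBS)-4-[(R)-Ar(TBS)(TBS-oxy)methyl]oxolan-3-yl]methyl 2,2-dimethylpropanoate | COc1cc([C@H](O[Si](C)(C)C(C)(C)C)[C@H]2CO[C@@H](c3ccc(O[Si](C)(C)C(C)(C)C)c(OC)c3)[C@@H]2COC(=O)C(C)(C)C)ccc1O[Si](C)(C)C(C)(C)C | intermediate
19 | [(2R,3S,4R)-4-[(R)-hydroxy(4-hydroxy-3-methoxyphenyl)methyl]-2-(4-hydroxy-3-methoxyphenyl)oxolan-3-yl]methyl 2,2-dimethylpropanoate | COc1cc([C@H](O)[C@H]2CO[C@@H](c3ccc(O)c(OC)c3)[C@@H]2COC(=O)C(C)(C)C)ccc1O | intermediate
20 | (2R,3S,4R)-2-(4-hydroxy-3-methoxyphenyl)-3-(hydroxymethyl)-4-[(R)-hydroxy(4-hydroxy-3-methoxyphenyl)methyl]oxolane | COc1cc([C@H](O)[C@H]2CO[C@@H](c3ccc(O)c(OC)c3)[C@@H]2CO)ccc1O | target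

**Totals**
Total steps: 10. Longest linear sequence: 8 steps (steps 1–6, 9, 10).

**Steps most likely to fail**

Step 9 (proposed new method). What may go wrong: cationic oligomerization of the enol ether, proton loss from the C2 cation back to a 3-substituted dihydrofuran, aryl transfer to the acyl carbon of the bridged ion, or capture of the C2 cation by the electron-rich ring on C7'. The fallback uses known chemistry, sets out from 9 and comes back at 18. Lactone 9 is enolized (LiN(i-Pr)2, THF, −78 °C) and hydroxymethylated with monomeric formaldehyde anti to the C4 side chain to give (3S,4R)-4-[(R)-Ar(TBS)(TBS-oxy)methyl]-3-(hydroxymethyl)oxolan-2-one F1. Reduction with i-Bu2AlH (2.2 equiv, −78 °C) gives the lactol diol (3S,4R)-4-[(R)-Ar(TBS)(TBS-oxy)methyl]-3-(hydroxymethyl)oxolan-2-ol F2. Acylation with t-BuCOCl/pyridine/4-(dimethylamino)pyridine gives the dipivalate [(3S,4R)-4-[(R)-Ar(TBS)(TBS-oxy)methyl]-2-(pivaloyloxy)oxolan-3-yl]methyl 2,2-dimethylpropanoate F3. F3 is ionized with ZnBr2 in toluene/Bu2O and arylated with the arylzinc bromide 16 (C-arylation of an anomeric acyloxy donor by an arylzinc reagent under acyl participation, here through the C9 pivalate) to return to 18.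

Step 6. What may go wrong: the reaction stalls at the anomeric mesylate or chloride without elimination, or the enol ether is hydrated or dimerized by traces of acid on work-up. The fallback sets out from 10 and comes back at 12. Lactol 10 is converted with MeOH and pyridinium p-toluenesulfonate into the chromatographically stable methyl acetal (4R)-4-[(R)-Ar(TBS)(TBS-oxy)methyl]-2-methoxyoxolane F4. F4 is then ionized with Me3SiOSO2CF3 in the presence of i-Pr2NEt (CH2Cl2, −20 → 23 °C), an acetal-to-enol-ether elimination through the oxocarbenium ion instead of an elimination of a sulfonate, to give 12.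

Step 4. What may go wrong: over-reduction of the methyl ester or of the newly formed lactone to the diol, endocyclic attack on the oxazolidinone, or base-induced silyl migration from the C7' oxygen to the new C5 alkoxide. The fallback sets out from 7 and comes back at 9. The auxiliary is removed hydrolytically (LiOH, H2O2, THF/H2O, 0 °C) to give the acid (2S)-2-[(R)-Ar(TBS)(TBS-oxy)methyl]-4-methoxy-4-oxobutanoic acid F5 with the methyl ester retained. BH3·SMe2 reduces the carboxylic acid chemoselectively, without a free alkoxide, to hydroxy ester 8, which is lactonized with pyridinium p-toluenesulfonate to 9.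

**Further compounds**
F1 | step 9 | (3S,4R)-4-[(R)-Ar(TBS)(TBS-oxy)methyl]-3-(hydroxymethyl)oxolan-2-one | COc1cc([C@H](O[Si](C)(C)C(C)(C)C)[C@H]2COC(=O)[C@@H]2CO)ccc1O[Si](C)(C)C(C)(C)C
F2 | step 9 | (3S,4R)-4-[(R)-Ar(TBS)(TBS-oxy)methyl]-3-(hydroxymethyl)oxolan-2-ol (anomer mixture) | COc1cc([C@H](O[Si](C)(C)C(C)(C)C)[C@H]2COC(O)[C@@H]2CO)ccc1O[Si](C)(C)C(C)(C)C
F3 | step 9 | [(3S,4R)-4-[(R)-Ar(TBS)(TBS-oxy)methyl]-2-(pivaloyloxy)oxolan-3-yl]methyl 2,2-dimethylpropanoate (anomer mixture) | COc1cc([C@H](O[Si](C)(C)C(C)(C)C)[C@H]2COC(OC(=O)C(C)(C)C)[C@@H]2COC(=O)C(C)(C)C)ccc1O[Si](C)(C)C(C)(C)C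
F4 | step 6 | (4R)-4-[(R)-Ar(TBS)(TBS-oxy)methyl]-2-methoxyoxolane (anomer mixture) | COc1cc([C@H](O[Si](C)(C)C(C)(C)C)[C@H]2COC(OC)C2)ccc1O[Si](C)(C)C(C)(C)C
F5 | step 4 | (2S)-2-[(R)-Ar(TBS)(TBS-oxy)methyl]-4-methoxy-4-oxobutanoic acid | COc1cc([C@H](O[Si](C)(C)C(C)(C)C)[C@H](CC(=O)OC)C(=O)O)ccc1O[Si](C)(C)C(C)(C)C
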